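**Retrosynthetic overview**
- Ring numbering used throughout (also for the future ring atoms of open-chain compounds): C1 = CH(OH), C2=C3(Me), C4 = CH(O-aroyl), C5, C6=C7(Me), C8–C10, C11 = CMe2.
- The ester is installed last, by site-selective 4-hydroxybenzoylation of the C4 hydroxyl of the macrocyclic (1R,4R)-diol.
- The only carbocycle, the cycloundecadiene, is closed at C3–C4 by a ligand-controlled Nozaki–Hiyama–Kishi cyclisation, which sets C4.
- C7–C8 comes from a B-alkyl Suzuki coupling with (E)-4-iodopent-3-en-1-ol; both E-trisubstituted alkenes come from syn-hydrozirconation/iodination of methyl alkynes.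
- C1–C2 and the first stereocentre come from a catalytic, metal-free enantioselective propynylation of 2,2-dimethylpent-4-enal.

Assumption: the sense of induction of the new alkynylation catalyst and of the chromium ligand cannot be predicted with certainty; the catalyst or ligand enantiomer that gives the drawn configuration (checked by Mosher ester analysis) is the one used.

IDPi = imidodiphosphorimidate Brønsted acid built from two homochiral 3,3′-bis[3,5-bis(trifluoromethyl)phenyl]-1,1′-binaphthalene-2,2′-diol units, the two phosphorus atoms bridged by N–H and each carrying a P=N–SO2CF3 group.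
L = (S)-N-[2-(4-isopropyl-4,5-dihydro-1,3-oxazol-2-yl)-6-methylphenyl]methanesulfonamide, CC(C)[C@H]1COC(=N1)c1cccc(C)c1NS(C)(=O)=O.

**Route**

Step 1
Reactants: 1 2,2-dimethylpent-4-enal; 2 trimethyl(prop-1-yn-1-yl)silane
Product: 4 (4S)-5,5-dimethyloct-7-en-2-yn-4-ol, via trimethylsilyl ether 3 (not isolated)
Conditions: IDPi (2 mol %), 2 (1.5 equiv), toluene, −60 °C; then MeOH, cat. HCl, 0 °C
Reagents that add atoms: none
Why: Proposed new method: the strong, confined IDPi acid is silylated in situ by 2 (protodesilylation), Me3Si–IDPi silylates the aldehyde oxygen to give an oxocarbenium ion held in the chiral anion pocket, 2 attacks it through its silicon-bearing carbon (β-silyl vinyl cation) and hands Me3Si+ back to the counteranion, so the C1–C2 bond and the C1 stereocentre are formed in one enantiodetermining ipso-alkynylation giving 4S; the closest known reactions are IDPi-catalysed Hosomi–Sakurai allylations and Mukaiyama aldol additions of aldehydes and Lewis-acid ipso-substitutions of alkynylsilanes, while a catalytic enantioselective addition of an alkynylsilane to an aldehyde by silylium counteranion catalysis has not been reported.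

Step 2
Reactants: 5 pent-3-yn-1-ol
Product: 8 (3E)-4-iodopent-3-en-1-ol, via alkenylzirconocene alkoxide 6 (not isolated), via iodoalkene zirconocene alkoxide 7 (not isolated)
Conditions: Cp2Zr(H)Cl (2.5 equiv), THF, rt; I2, 0 °C; aq. NH4Cl
Reagents that add atoms: iodine, II
Why: Hydrozirconation is a syn addition and, with excess Cp2Zr(H)Cl, zirconium settles on the less hindered methyl-bearing alkyne carbon, so iodinolysis with retention gives the E-iodoalkene (hydrozirconation–iodination).

Step 3
Reactants: 4 (4S)-5,5-dimethyloct-7-en-2-yn-4-ol; 8 (3E)-4-iodopent-3-en-1-ol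
Product: 10 (3E,9S)-4,8,8-trimethyldodec-3-en-10-yne-1,9-diol, via alkylborane 9 (not isolated)
Conditions: 9-BBN (1.2 equiv), THF, 0 °C → rt; then 8, Pd(dppf)Cl2 (5 mol %), AsPh3, Cs2CO3, DMF–H2O, rt
Reagents that add atoms: none
Why: 9-BBN hydroborates the monosubstituted alkene far faster than the hindered internal alkyne or the neopentyl-type hydroxyl, and the B-alkyl Suzuki–Miyaura coupling joins C8 to C7 with retention of the E geometry, no stereocentre being touched.

Step 4
Reactants: 10 (3E,9S)-4,8,8-trimethyldodec-3-en-10-yne-1,9-diol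
Product: 13 (3E,9R,10E)-11-iodo-4,8,8-trimethyldodeca-3,10-diene-1,9-diol, via tris-zirconocene adduct 11 (not isolated), via iodoalkene bis-zirconocene alkoxide 12 (not isolated)
Conditions: Cp2Zr(H)Cl (4 equiv), THF, 40 °C; I2, 0 °C; aq. NH4Cl
Reagents that add atoms: iodine, II
Why: With the terminal alkene already consumed, syn-hydrozirconation of the methyl alkyne places zirconium on the methyl-bearing carbon, away from the zirconium alkoxide beside the quaternary carbon, and iodinolysis gives the E-iodoalkene with the trisubstituted alkene untouched (hydrozirconation–iodination); the carbinol centre is not involved and its descriptor changes from S to R only because the alkyne has become an alkene.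

Step 5
Reactants: 13 (3E,9R,10E)-11-iodo-4,8,8-trimethyldodeca-3,10-diene-1,9-diol
Product: 14 (3E,9R,10E)-9-hydroxy-11-iodo-4,8,8-trimethyldodeca-3,10-dienal
Conditions: TEMPO (10 mol %), PhI(OAc)2 (1.1 equiv), CH2Cl2, 0 °C → rt
Reagents that add atoms: none
Why: Oxoammonium oxidation (TEMPO/PhI(OAc)2) is selective for the primary alcohol over the neopentyl-type secondary allylic alcohol, and its near-neutral conditions keep the β,γ-unsaturated aldehyde from conjugating.

Step 6
Reactants: 14 (3E,9R,10E)-9-hydroxy-11-iodo-4,8,8-trimethyldodeca-3,10-dienal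
Product: 17 (1R,2E,4R,6E)-3,7,11,11-tetramethylcycloundeca-2,6-diene-1,4-diol, via alkenylchromium chloride 15 (not isolated), via chromium alkoxide 16 (not isolated)
Conditions: CrCl2 (4 equiv), L (4.4 equiv), Et3N, NiCl2 (5 mol %), THF, 3 mM (slow addition), rt; aq. NH4Cl
Reagents that add atoms: none
Why: Intramolecular Nozaki–Hiyama–Kishi reaction: nickel-mediated activation of the alkenyl iodide, transfer to chromium and addition of the E-alkenylchromium to the aldehyde close the 11-membered ring at C3–C4 with retention of alkene geometry, the chiral oxazoline sulfonamide on chromium directing the aldehyde face so that C4 is formed R.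

Step 7
Reactants: 17 (1R,2E,4R,6E)-3,7,11,11-tetramethylcycloundeca-2,6-diene-1,4-diol; 18 4-acetoxybenzoyl chloride
Product: 20 (1R,2E,4R,9E)-4-hydroxy-2,5,5,9-tetramethylcycloundeca-2,9-dien-1-yl 4-hydroxybenzoate, via acetoxybenzoate ester 19 (not isolated)
Conditions: 18 (1.1 equiv), pyridine, DMAP (5 mol %), CH2Cl2, −20 → 0 °C; then pyrrolidine (3 equiv), rt
Reagents that add atoms: none
Why: DMAP-catalysed acylation takes place at the C4 hydroxyl, which is far less hindered than the C1 hydroxyl beside the quaternary carbon, with retention at C4, and pyrrolidine then cleaves only the activated aryl acetate by aminolysis while the secondary alkyl benzoate is inert (site-selective esterification, then chemoselective deacetylation).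

**Compound list**

1 | 2,2-dimethylpent-4-enal | O=CC(C)(C)CC=C | starting material
2 | trimethyl(prop-1-yn-1-yl)silane | CC#C[Si](C)(C)C | starting material
3 | trimethyl{[(4S)-5,5-dimethyloct-7-en-2-yn-4-yl]oxy}silane | CC#C[C@@H](O[Si](C)(C)C)C(C)(C)CC=C | intermediate
4 | (4S)-5,5-dimethyloct-7-en-2-yn-4-ol | CC#C[C@@H](O)C(C)(C)CC=C | intermediate
5 | pent-3-yn-1-ol | CC#CCCO | starting material
6 | (3E)-pent-3-en-1-ol carrying Cp2Zr(Cl) on C4 and on the oxygen | C/C(=C\CCO[Zr](Cl)(C1C=CC=C1)C1C=CC=C1)[Zr](Cl)(C1C=CC=C1)C1C=CC=C1 | intermediate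
7 | Cp2Zr(Cl) alkoxide of (3E)-4-iodopent-3-en-1-ol | C/C(I)=C\CCO[Zr](Cl)(C1C=CC=C1)C1C=CC=C1 | intermediate
8 | (3E)-4-iodopent-3-en-1-ol | C/C(I)=C\CCO | intermediate
9 | 9-[(5S)-5-hydroxy-4,4-dimethyloct-6-yn-1-yl]-9-borabicyclo[3.3.1]nonane | CC#C[C@@H](O)C(C)(C)CCCB1C2CCCC1CCC2 | intermediate
10 | (3E,9S)-4,8,8-trimethyldodec-3-en-10-yne-1,9-diol | CC#C[C@@H](O)C(C)(C)CCC/C(C)=C/CCO | intermediate
11 | (3E,9R,10E)-4,8,8-trimethyldodeca-3,10-diene-1,9-diol carrying Cp2Zr(Cl) on C11 and on both oxygens | C/C(=C\[C@@H](O[Zr](Cl)(C1C=CC=C1)C1C=CC=C1)C(C)(C)CCC/C(C)=C/CCO[Zr](Cl)(C1C=CC=C1)C1C=CC=C1)[Zr](Cl)(C1C=CC=C1)C1C=CC=C1 | intermediate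
12 | bis[Cp2Zr(Cl)] dialkoxide of (3E,9R,10E)-11-iodo-4,8,8-trimethyldodeca-3,10-diene-1,9-diol | I/C(C)=C/[C@@H](O[Zr](Cl)(C1C=CC=C1)C1C=CC=C1)C(C)(C)CCC/C(C)=C/CCO[Zr](Cl)(C1C=CC=C1)C1C=CC=C1 | intermediate
13 | (3E,9R,10E)-11-iodo-4,8,8-trimethyldodeca-3,10-diene-1,9-diol | I/C(C)=C/[C@@H](O)C(C)(C)CCC/C(C)=C/CCO | intermediate
14 | (3E,9R,10E)-9-hydroxy-11-iodo-4,8,8-trimethyldodeca-3,10-dienal | I/C(C)=C/[C@@H](O)C(C)(C)CCC/C(C)=C/CC=O | intermediate
15 | chlorido[(2E,4R,10E)-4-hydroxy-5,5,9-trimethyl-12-oxododeca-2,10-dien-2-yl]chromium carrying deprotonated L (trivalent chromium; 14 with chromium in place of iodine) | Cl[Cr](N(c1c(C)cccc1C1=N[C@@H](C(C)C)CO1)S(C)(=O)=O)/C(C)=C/[C@@H](O)C(C)(C)CCC/C(C)=C/CC=O | intermediate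
16 | chromium alkoxide of 17 through the C4 oxygen, chromium carrying chloride and deprotonated L (trivalent chromium) | C/C1=C\C[C@@H](O[Cr](Cl)N(c2c(C)cccc2C2=N[C@@H](C(C)C)CO2)S(C)(=O)=O)/C(C)=C/[C@@H](O)C(C)(C)CCC1 | intermediate
17 | (1R,2E,4R,6E)-3,7,11,11-tetramethylcycloundeca-2,6-diene-1,4-diol | C/C1=C\C[C@@H](O)/C(C)=C/[C@@H](O)C(C)(C)CCC1 | intermediate
18 | 4-acetoxybenzoyl chloride | CC(=O)Oc1ccc(cc1)C(Cl)=O | starting material
19 | (1R,2E,4R,9E)-4-hydroxy-2,5,5,9-tetramethylcycloundeca-2,9-dien-1-yl 4-acetoxybenzoate | C/C1=C\C[C@@H](OC(=O)c2ccc(OC(C)=O)cc2)/C(C)=C/[C@@H](O)C(C)(C)CCC1 | intermediate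
20 | (1R,2E,4R,9E)-4-hydroxy-2,5,5,9-tetramethylcycloundeca-2,9-dien-1-yl 4-hydroxybenzoate | C/C1=C\C[C@@H](OC(=O)c2ccc(O)cc2)/C(C)=C/[C@@H](O)C(C)(C)CCC1 | target

**Step count**

Total steps: 7. Longest linear sequence: 6 (steps 1, 3, 4, 5, 6, 7, from 2,2-dimethylpent-4-enal); step 2 is a one-step side branch.

**Steps most likely to fail, with fallbacks**

Step 1 (the proposed new alkynylation). The alkynylsilane may be too weak a nucleophile, the activated aldehyde may react with its own alkene in a Prins-type way, or the ee may be low. The fallback is known chemistry and sets out from 1 and returns at 4. Addition of 1-propynylmagnesium bromide to 1 gives racemic 5,5-dimethyloct-7-en-2-yn-4-ol F1. Dess–Martin oxidation gives 5,5-dimethyloct-7-en-2-yn-4-one F2. Corey–Bakshi–Shibata reduction with (S)-Me-CBS oxazaborolidine (10 mol %) and catecholborane at −78 °C, in which the tert-alkyl group acts as the large and the propynyl group as the small substituent, gives 4. The first stereocentre stays catalytic and metal-free, at the cost of two extra steps.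

Step 4 (hydrozirconation–iodination of the diol). Addition to the alkyne beside the quaternary carbon may be slow or not fully regioselective. The fallback sets out from 10 and returns at 17, bypassing steps 4 to 6. Selective TEMPO/PhI(OAc)2 oxidation of the primary alcohol gives (3E,9S)-9-hydroxy-4,8,8-trimethyldodec-3-en-10-ynal F3. A reductive alkyne–aldehyde macrocyclisation with Ni(cod)2 (zerovalent nickel), PBu3 and Et3B then adds H and the aldehyde carbon syn across the alkyne, with the C–C bond at the methyl-bearing carbon, and gives 17. The C4 epimer formed alongside is treated as in the fallback for step 6.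

Step 6 (macrocyclisation and C4 configuration). The ring closure may oligomerise, or the ligand may not override the macrocycle's own facial preference. The fallback sets out from 14 and returns at 20. Cyclisation is run without ligand (CrCl2, cat. NiCl2, DMSO, high dilution). If it gives mainly (1R,2E,4S,6E)-3,7,11,11-tetramethylcycloundeca-2,6-diene-1,4-diol F4, this epimer is esterified with inversion by a Mitsunobu reaction with unprotected 4-hydroxybenzoic acid (PPh3, DIAD, THF). The carboxylic acid reacts in preference to the phenol and the C1 hydroxyl is too hindered to react, so 20 is obtained directly. Either C4 epimer of the diol can therefore be carried to the target.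

**Further compounds**

F1 | step 1 | racemic 5,5-dimethyloct-7-en-2-yn-4-ol | CC#CC(O)C(C)(C)CC=C
F2 | step 1 | 5,5-dimethyloct-7-en-2-yn-4-one | CC#CC(=O)C(C)(C)CC=C
F3 | step 4 | (3E,9S)-9-hydroxy-4,8,8-trimethyldodec-3-en-10-ynal | CC#C[C@@H](O)C(C)(C)CCC/C(C)=C/CC=O
F4 | step 6 | (1R,2E,4S,6E)-3,7,11,11-tetramethylcycloundeca-2,6-diene-1,4-diol | C/C1=C\C[C@H](O)/C(C)=C/[C@@H](O)C(C)(C)CCC1
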